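## Retrosynthetic overview

1. Artelasticin is a 5,7-dihydroxyflavone with prenyl groups on C6 and C8 of ring A and on C3 of ring C; the last disconnection only removes two silyl ethers from the 2'- and 4'-oxygens of ring B.
2. Ring C is cut at C4–C4a and O1–C2, which leaves 2,4-diprenylphloroglucinol and ethyl 2-[2,4-bis(tert-butyldimethylsilyloxy)benzoyl]-5-methylhex-4-enoate. The strategy rests on one feature: the single unsubstituted ring carbon of the phloroglucinol (future C4a) lies on a mirror plane that also contains future C7, so the two flanking hydroxyls are equivalent, either may become O1, and only one regioisomer can form with all three prenyl groups already in place.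
3. The keto ester is cut between its α-carbon and the aroyl carbon: aldol addition of ethyl 5-methylhex-4-enoate (from a Johnson–Claisen rearrangement) to bis-silylated 2,4-dihydroxybenzaldehyde, then oxidation. An alkoxide-mediated carboxylation of a silylated acetophenone is avoided, because alkoxide would strip the aryl silyl ethers and the freed 2'-phenoxide would lactonise to a 4-hydroxycoumarin.
4. The phloroglucinol partner comes from double C-prenylation of phloroglucinol.
5. Ring order: rings A and B are bought; ring C is the only ring made, in step 6.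

Key step: step 6

Remark: the target has no stereocentre, so aldol 12 is carried on as its mixture of diastereomers; both of its stereocentres are erased in steps 5 and 6.

## Route

Step 1
Reactants: 1 phloroglucinol; 2 prenyl bromide
Product: 4 2,4-diprenylphloroglucinol, via 2-prenylphloroglucinol 3 (not isolated)
Conditions: 2 (2.0 equiv), 10% aq KOH (2.2 equiv), 0 °C → rt, Ar; acidify, chromatography (recovered mono-prenyl 3 is resubmitted)
Reagents that add atoms: none
Why: C-alkylation of an ambident phenolate in water, where solvation of oxygen directs the allylic bromide to carbon; after the first prenyl group the two remaining ring carbons are equivalent, so the second alkylation can only give the 2,4-isomer, which should be separable from mono- and tri-alkylated material.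

Step 2
Reactants: 5 2,4-dihydroxybenzaldehyde
Product: 6 2,4-bis(tert-butyldimethylsilyloxy)benzaldehyde
Conditions: TBSCl (2.5 equiv), imidazole (5 equiv), DMF, 0 °C → rt
Reagents that add atoms: tert-butyldimethylsilyl chloride, CC(C)(C)[Si](C)(C)Cl
Why: Imidazole-promoted silylation of phenols; the excess of reagent should carry the hydrogen-bonded 2-hydroxyl, which reacts more slowly than the 4-hydroxyl, to the bis-silyl ether.

Step 3
Reactants: 7 2-methylbut-3-en-2-ol; 8 triethyl orthoacetate
Product: 10 ethyl 5-methylhex-4-enoate, via mixed ketene acetal 9 (not isolated)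
Conditions: MeC(OEt)3 (4 equiv), EtCO2H (cat.), 140 °C, EtOH distilled off
Reagents that add atoms: none
Why: Johnson–Claisen rearrangement, in which acid-catalysed exchange gives ketene acetal 9 and its [3,3]-sigmatropic shift forms the new C–C bond at the vinyl terminus and leaves the prenyl-type trisubstituted alkene, for which no E/Z question arises.

Step 4
Reactants: 10 ethyl 5-methylhex-4-enoate; 6 2,4-bis(tert-butyldimethylsilyloxy)benzaldehyde
Product: 12 ethyl 2-{[2,4-bis(tert-butyldimethylsilyloxy)phenyl](hydroxy)methyl}-5-methylhex-4-enoate (racemic syn/anti mixture), via lithium enolate 11 (not isolated)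
Conditions: LiN(i-Pr)2 (1.15 equiv), THF, −78 °C; then 6, −78 °C; AcOH/THF quench at −78 °C
Reagents that add atoms: none
Why: Lithium ester-enolate aldol addition, run and quenched cold so that the aldolate has no time for silyl transfer from the neighbouring aryl silyl ether or for retro-aldol; the two new stereocentres form without control and are erased later (the carbinol in step 5, the α-carbon in step 6).

Step 5
Reactants: 12 ethyl 2-{[2,4-bis(tert-butyldimethylsilyloxy)phenyl](hydroxy)methyl}-5-methylhex-4-enoate
Product: 13 ethyl 2-[2,4-bis(tert-butyldimethylsilyloxy)benzoyl]-5-methylhex-4-enoate (racemic)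
Conditions: Dess–Martin periodinane (1.3 equiv), CH2Cl2, 0 °C → rt
Reagents that add atoms: none
Why: Dess–Martin oxidation of a secondary benzylic alcohol to the ketone under non-basic conditions that should leave the aryl silyl ethers and the trisubstituted alkene untouched; no alkoxide or enolate of the silyloxyaryl ketone is generated.

Step 6
Reactants: 4 2,4-diprenylphloroglucinol; 13 ethyl 2-[2,4-bis(tert-butyldimethylsilyloxy)benzoyl]-5-methylhex-4-enoate
Product: 16 2',4'-bis-O-(tert-butyldimethylsilyl)artelasticin, via aroyl(prenyl)ketene 14 (not isolated), via C-acylated 1,3-diketone 15 (not isolated)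
Conditions: 4 (1.5 equiv), 13 (1.0 equiv), degassed neat melt (or minimal Ph2O), 235 °C, Ar sweep to carry off EtOH and H2O, 1–2 h
Reagents that add atoms: none
Why: Without acid or base, 13 loses ethanol to aroyl(prenyl)ketene 14, which acylates 4 at its only unsubstituted ring carbon (directly, or by reversible O-acylation and thermal acyl shift) to give diketone 15, and a flanking phenol then adds to the aryl ketone and water is lost to give the 4-pyranone. The closest known reaction is the Mentzer thermal pyrone synthesis, in which phloroglucinols, C-alkylated ones included, condense with α-substituted aroylacetates to 3-substituted 5,7-dihydroxyflavones. Ring C, the only ring formed, closes by 6-exo-trig attack of the phenol oxygen on the ketone carbonyl followed by dehydration. No stereocentre is created, and the racemic α-carbon of 13 ends as the sp2 carbon C3. The step needs a chromone and not a coumarin, and one regioisomer: the ester carbon becomes C4 because the ketene path forms the C–C bond there while the absence of acid shuts off Pechmann-type attack on the ketone, the silyl group on the 2'-oxygen blocks lactonisation to a 4-hydroxycoumarin, and the mirror plane of 4 makes the two flanking hydroxyls equivalent. The melt is neutral, so nothing catalyses closure of the ortho-prenyl phenols to chromans, and the excess of 4 should trap the ketene as fast as it forms.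

Step 7
Reactants: 16 2',4'-bis-O-(tert-butyldimethylsilyl)artelasticin
Product: 17 artelasticin
Conditions: Bu4NF (2.5 equiv), AcOH (2.5 equiv), THF, 0 °C, Ar
Reagents that add atoms: none
Why: Fluoride-induced cleavage of aryl silyl ethers driven by Si–F bond formation, buffered with acetic acid so that the polyphenol is not held as an air-sensitive phenoxide and the three prenyl groups meet neither strong acid nor strong base.

## Compound list

1 | phloroglucinol (benzene-1,3,5-triol) | Oc1cc(O)cc(O)c1 | starting material
2 | prenyl bromide (1-bromo-3-methylbut-2-ene) | CC(C)=CCBr | starting material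
3 | 2-prenylphloroglucinol, formed in the flask | CC(C)=CCc1c(O)cc(O)cc1O | intermediate
4 | 2,4-diprenylphloroglucinol [2,4-bis(3-methylbut-2-enyl)benzene-1,3,5-triol] | Oc1cc(O)c(CC=C(C)C)c(O)c1CC=C(C)C | intermediate
5 | 2,4-dihydroxybenzaldehyde | O=Cc1ccc(O)cc1O | starting material
6 | 2,4-bis(tert-butyldimethylsilyloxy)benzaldehyde | O=Cc1ccc(O[Si](C)(C)C(C)(C)C)cc1O[Si](C)(C)C(C)(C)C | intermediate
7 | 2-methylbut-3-en-2-ol | C=CC(C)(C)O | starting material
8 | triethyl orthoacetate | CCOC(C)(OCC)OCC | starting material
9 | mixed ketene acetal 1-ethoxy-1-(2-methylbut-3-en-2-yloxy)ethene, formed in the flask | C=C(OCC)OC(C)(C)C=C | intermediate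
10 | ethyl 5-methylhex-4-enoate | CCOC(=O)CCC=C(C)C | intermediate
11 | lithium enolate of ethyl 5-methylhex-4-enoate, formed in the flask | [Li+].CCOC([O-])=CCC=C(C)C | intermediate
12 | ethyl 2-{[2,4-bis(tert-butyldimethylsilyloxy)phenyl](hydroxy)methyl}-5-methylhex-4-enoate, racemic mixture of syn and anti diastereomers | CCOC(=O)C(CC=C(C)C)C(O)c1ccc(O[Si](C)(C)C(C)(C)C)cc1O[Si](C)(C)C(C)(C)C | intermediate
13 | ethyl 2-[2,4-bis(tert-butyldimethylsilyloxy)benzoyl]-5-methylhex-4-enoate, racemic | CCOC(=O)C(CC=C(C)C)C(=O)c1ccc(O[Si](C)(C)C(C)(C)C)cc1O[Si](C)(C)C(C)(C)C | intermediate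
14 | 2-[2,4-bis(tert-butyldimethylsilyloxy)benzoyl]-5-methylhexa-1,4-dien-1-one (aroyl(prenyl)ketene), formed in the flask | O=C=C(CC=C(C)C)C(=O)c1ccc(O[Si](C)(C)C(C)(C)C)cc1O[Si](C)(C)C(C)(C)C | intermediate
15 | 1-[2,4-bis(tert-butyldimethylsilyloxy)phenyl]-2-(3-methylbut-2-enyl)-3-[2,4,6-trihydroxy-3,5-bis(3-methylbut-2-enyl)phenyl]propane-1,3-dione, formed in the flask | CC(C)=CCC(C(=O)c1ccc(O[Si](C)(C)C(C)(C)C)cc1O[Si](C)(C)C(C)(C)C)C(=O)c1c(O)c(CC=C(C)C)c(O)c(CC=C(C)C)c1O | intermediate
16 | 2',4'-bis-O-(tert-butyldimethylsilyl)artelasticin [2-[2,4-bis(tert-butyldimethylsilyloxy)phenyl]-5,7-dihydroxy-3,6,8-tris(3-methylbut-2-enyl)chromen-4-one] | CC(C)=CCc1c(O)c(CC=C(C)C)c2oc(-c3ccc(O[Si](C)(C)C(C)(C)C)cc3O[Si](C)(C)C(C)(C)C)c(CC=C(C)C)c(=O)c2c1O | intermediate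
17 | artelasticin [2-(2,4-dihydroxyphenyl)-5,7-dihydroxy-3,6,8-tris(3-methylbut-2-enyl)chromen-4-one] | CC(C)=CCc1c(O)c(CC=C(C)C)c2oc(-c3ccc(O)cc3O)c(CC=C(C)C)c(=O)c2c1O | target

## Step count and risks

Total step count: 7. Longest linear sequence: 5 steps (steps 2, 4, 5, 6, 7, or equally steps 3, 4, 5, 6, 7).

Steps most likely to fail:

**Step 6.** At about 235 °C the ortho-prenylphenol units may react faster than the annulation, by closure of a phenol onto the neighbouring prenyl double bond or by ene-type and oxidative degradation. Silyl exchange with the free phenols is a lesser worry, since any partly desilylated flavone still converges on 17 in step 7.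

The fallback sets out from 1 and 13 and comes back at 16. It keeps the thermal annulation but takes the prenyl groups off ring A while it runs. Compound 1 is C-allylated with allyl bromide in aqueous KOH in the manner of step 1, through 2-allylphloroglucinol F1, to 2,4-diallylphloroglucinol F2. Ortho-allylphenols tolerate this temperature, being the usual products of thermal Claisen rearrangements. The melt of F2 with 13 should pass through ketene 14 and the diallyl diketone F3 to the 6,8-diallylflavone F4. Double cross-metathesis of F4 with excess 2-methylbut-2-ene, using second-generation Grubbs catalyst (H2IMes)(PCy3)Cl2Ru=CHPh in CH2Cl2 at 40 °C, then turns both allyl groups into prenyl groups and gives 16. The trisubstituted 3-prenyl alkene is a poor metathesis partner and should stay as it is.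

**Step 1.** The alkylation may not stop cleanly at two prenyl groups on carbon (under- and over-alkylation, O-alkylation, geminal dialkylation with loss of aromaticity), so that the wanted compound is a minor part of the mixture.

The fallback sets out from 1 and comes back at 4. Compound 1 is converted with chloromethyl methyl ether and i-Pr2NEt in CH2Cl2 into 1,3,5-tris(methoxymethoxy)benzene F5. Directed ortho-lithiation with n-BuLi in THF at 0 °C, between two acetal oxygens, gives 2,4,6-tris(methoxymethoxy)phenyllithium F6, which is alkylated with 2 to 1,3,5-tris(methoxymethoxy)-2-(3-methylbut-2-enyl)benzene F7. A second lithiation, possible only at the two equivalent remaining positions, gives 2,4,6-tris(methoxymethoxy)-3-(3-methylbut-2-enyl)phenyllithium F8 and, with 2, 1,3,5-tris(methoxymethoxy)-2,4-bis(3-methylbut-2-enyl)benzene F9. Brief treatment with dilute HCl in MeOH at room temperature removes the three acetals and gives 4. Each prenyl group is thus placed one at a time at a position fixed by its two flanking oxygens.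

**Step 4.** The lithium aldolate may take over the silyl group from the neighbouring 2-silyloxy oxygen (1,5 oxygen-to-oxygen shift) or revert by retro-aldol before the quench.

The fallback sets out from 10 and 6 and comes back at 12. Enolate 11 is trapped with Me3SiCl at −78 °C as the silyl ketene acetal 1-ethoxy-5-methyl-1-(trimethylsilyloxy)hexa-1,4-diene F10. This adds to 6 under BF3·OEt2 in CH2Cl2 at −78 °C (Mukaiyama aldol), so no basic alkoxide is ever formed next to the aryl silyl ether, and aqueous work-up gives 12.

## Further compounds

F1 | step 6 | 2-allylphloroglucinol | C=CCc1c(O)cc(O)cc1O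
F2 | step 6 | 2,4-diallylphloroglucinol | Oc1cc(O)c(CC=C)c(O)c1CC=C
F3 | step 6 | 1-[2,4-bis(tert-butyldimethylsilyloxy)phenyl]-3-(3,5-diallyl-2,4,6-trihydroxyphenyl)-2-(3-methylbut-2-enyl)propane-1,3-dione | CC(C)=CCC(C(=O)c1ccc(O[Si](C)(C)C(C)(C)C)cc1O[Si](C)(C)C(C)(C)C)C(=O)c1c(O)c(CC=C)c(O)c(CC=C)c1O
F4 | step 6 | 6,8-diallyl-2-[2,4-bis(tert-butyldimethylsilyloxy)phenyl]-5,7-dihydroxy-3-(3-methylbut-2-enyl)chromen-4-one | C=CCc1c(O)c(CC=C)c2oc(-c3ccc(O[Si](C)(C)C(C)(C)C)cc3O[Si](C)(C)C(C)(C)C)c(CC=C(C)C)c(=O)c2c1O
F5 | step 1 | 1,3,5-tris(methoxymethoxy)benzene | COCOc1cc(OCOC)cc(OCOC)c1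
F6 | step 1 | 2,4,6-tris(methoxymethoxy)phenyllithium | [Li]c1c(OCOC)cc(OCOC)cc1OCOC
F7 | step 1 | 1,3,5-tris(methoxymethoxy)-2-(3-methylbut-2-enyl)benzene | COCOc1cc(OCOC)c(CC=C(C)C)c(OCOC)c1
F8 | step 1 | 2,4,6-tris(methoxymethoxy)-3-(3-methylbut-2-enyl)phenyllithium | [Li]c1c(OCOC)c(CC=C(C)C)c(OCOC)cc1OCOC
F9 | step 1 | 1,3,5-tris(methoxymethoxy)-2,4-bis(3-methylbut-2-enyl)benzene | COCOc1cc(OCOC)c(CC=C(C)C)c(OCOC)c1CC=C(C)C
F10 | step 4 | 1-ethoxy-5-methyl-1-(trimethylsilyloxy)hexa-1,4-diene | CCOC(=CCC=C(C)C)O[Si](C)(C)C
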